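**Remark (assumption):** the target has no stereocentre and is achiral, so no stereocontrol is needed. Ring A is the phenol ring (C1 = C–OH, C2 = C–OAr, Br on C3, C5, C6); ring B is the 2,4-dibromophenoxy ring (C1'–C6').

**Retrosynthetic overview**
- Target 16 ⇒ phenol 15 by removing the C6 bromine (amine-mediated ortho-bromination forward); 15 ⇒ methyl ether 13 (BBr3 forward).
- The strategy rests on ring B: C1' (on oxygen), C2'–Br and C4'–Br. Ring B of 13 is cut at C1'–C2' and C5'–C6', so C2'–C5' with both bromines come from C3–C6 of 3,5-dibromo-2-pyrone 11, and C1'/C6' from the aryl ethynyl ether 8 ([4+2], then loss of CO2).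
- 8 ⇒ bromoenol ether 7 ⇒ vinyl ether 5 ⇒ 2-bromoethyl ether 4 ⇒ 2,4-dibromo-6-methoxyphenol 2 + 1,2-dibromoethane 3; 2 ⇒ guaiacol 1; 11 ⇒ coumalic acid 9.
- Ring A is bought with guaiacol; ring B is the only ring formed (step 7).

Key step: step 7

**Route**

Step 1
Reactants: 1 guaiacol (2-methoxyphenol)
Product: 2 2,4-dibromo-6-methoxyphenol
Conditions: Br2 (2.05 equiv), CH2Cl2, 0 °C → rt
Reagents that add atoms: bromine, BrBr
Why: Electrophilic aromatic bromination is directed by the free OH (the stronger donor) to its para position and its one open ortho position, and the stoichiometry should stop it at the dibromide.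

Step 2
Reactants: 2 2,4-dibromo-6-methoxyphenol; 3 1,2-dibromoethane (5 equiv)
Product: 4 1,5-dibromo-2-(2-bromoethoxy)-3-methoxybenzene
Conditions: K2CO3, DMF, 70 °C
Reagents that add atoms: none
Why: Williamson ether synthesis at a primary sp3 carbon should tolerate the doubly ortho-substituted phenoxide, and the excess of 3 suppresses double alkylation.

Step 3
Reactants: 4 1,5-dibromo-2-(2-bromoethoxy)-3-methoxybenzene
Product: 5 1,5-dibromo-2-(ethenyloxy)-3-methoxybenzene
Conditions: KOtBu (1.5 equiv), THF, 0 °C → rt
Reagents that add atoms: none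
Why: E2 dehydrobromination of a 2-bromoethyl aryl ether with a hindered alkoxide is the standard entry to aryl vinyl ethers, and the aryl bromides are inert to alkoxide at this temperature.

Step 4
Reactants: 5 1,5-dibromo-2-(ethenyloxy)-3-methoxybenzene
Product: 7 1,5-dibromo-2-{[(Z)-2-bromoethenyl]oxy}-3-methoxybenzene, via 1,2-dibromoethyl ether 6 (not isolated)
Conditions: Br2 (1.0 equiv), CH2Cl2, −78 °C; then DBU (1.5 equiv), −78 °C → rt
Reagents that add atoms: bromine, BrBr
Why: Bromine addition to the electron-rich vinyl ether is far faster than attack on the deactivated arene, and base-induced dehydrobromination of the α-bromo ether should give the 2-bromoenol ether (mainly Z; the E isomer or any 1-bromovinyl isomer would give the same alkyne in step 5).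

Step 5
Reactants: 7 1,5-dibromo-2-{[(Z)-2-bromoethenyl]oxy}-3-methoxybenzene
Product: 8 1,5-dibromo-2-(ethynyloxy)-3-methoxybenzene
Conditions: KOtBu (2.2 equiv), THF, −78 → 0 °C; cold pH 7 buffer, pentane extraction, short basic alumina plug; used at once as a toluene solution
Reagents that add atoms: none
Why: E2 dehydrobromination of a bromoenol ether with KOtBu (H and Br anti in the Z isomer) is a known route to aryl ynol ethers and avoids alkyllithium or amide bases, which would cause bromine–lithium exchange or aryne formation on the ring.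

Step 6
Reactants: 9 coumalic acid (2-oxo-2H-pyran-5-carboxylic acid)
Product: 11 3,5-dibromo-2H-pyran-2-one, via 5-bromo-2H-pyran-2-one 10 (not isolated)
Conditions: NBS (2.5 equiv), LiOAc, MeCN–H2O, rt
Reagents that add atoms: N-bromosuccinimide, O=C1CCC(=O)N1Br
Why: Ipso-bromodecarboxylation of the carboxylate at C5 (Hunsdiecker-type) followed by electrophilic bromination at C3, the other nucleophilic carbon of the pyrone, is the established preparation of this dibromopyrone.

Step 7
Reactants: 8 1,5-dibromo-2-(ethynyloxy)-3-methoxybenzene; 11 3,5-dibromo-2H-pyran-2-one (1.5 equiv)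
Product: 13 1,5-dibromo-2-(2,4-dibromophenoxy)-3-methoxybenzene, via bridged lactone 12 (not isolated)
Conditions: toluene, BHT (cat.), 110 °C, sealed tube, slow addition of 8 to 11
Reagents that add atoms: none
Why: The electron-poor diene of 11 (C3=C4–C5=C6) and the electron-rich alkyne of 8 should combine in an intermolecular, asynchronous inverse-demand [4+2] cycloaddition, the terminal alkyne carbon bonding to the electrophilic C6 of the pyrone and the oxygen-bearing carbon to C3–Br, to give the 2-oxabicyclo[2.2.2]octadienone 12. Lactone 12 should lose CO2 by retro-[4+2] at the reaction temperature, so ring B (C1'–C6') is closed by cycloaddition and cycloreversion with no oxidation or elimination step and no chance to expel the aryloxy group. The closest known reaction type is the Diels–Alder/CO2-extrusion benzannulation of 2-pyrones with alkynes, together with the ambiphilic diene behaviour of 3,5-dibromo-2-pyrone toward electron-rich π-partners. No stereocentre remains, because the two bridgehead centres of racemic 12 are destroyed on aromatisation. The selectivity needed is regiochemical (aryloxy carbon next to the C3 bromine, giving 2,4- and not 3,5-dibromophenoxy); it should be secured by the matched polarisation of the ynol ether (nucleophilic β-carbon) and the pyrone (C6 as the vinylogous acceptor terminus), the same sense that alkyl vinyl ethers show with bromo-2-pyrones. Slow addition of 8 to an excess of hot 11 keeps the ynol ether dilute and should suppress its self-condensation.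

Step 8
Reactants: 13 1,5-dibromo-2-(2,4-dibromophenoxy)-3-methoxybenzene
Product: 15 3,5-dibromo-2-(2,4-dibromophenoxy)phenol, via aryloxydibromoborane 14 (not isolated)
Conditions: BBr3 (3 equiv), CH2Cl2, −78 °C → rt; then H2O, 0 °C
Reagents that add atoms: none
Why: Lewis-acid-mediated cleavage of an aryl methyl ether (bromide attacks the O-methyl carbon of the boron complex) leaves the diaryl ether C–O bonds and the aryl bromides untouched, and hydrolysis of the borane ester frees the phenol.

Step 9
Reactants: 15 3,5-dibromo-2-(2,4-dibromophenoxy)phenol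
Product: 16 3,5,6-tribromo-2-(2,4-dibromophenoxy)phenol (= 2,3,5-tribromo-6-(2,4-dibromophenoxy)phenol)
Conditions: NBS (1.05 equiv), i-Pr2NH (10 mol%), CH2Cl2, 0 °C → rt
Reagents that add atoms: N-bromosuccinimide, O=C1CCC(=O)N1Br
Why: Amine-mediated ortho-selective bromination of phenols (an N-bromoamine hydrogen-bonded to the OH delivers bromine) should functionalise C6, the only open ortho carbon, while C4 is flanked by the C3 and C5 bromines and ring B is deactivated.

**Compound list**
1 | guaiacol (2-methoxyphenol) | COc1ccccc1O | starting material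
2 | 2,4-dibromo-6-methoxyphenol | COc1cc(Br)cc(Br)c1O | intermediate
3 | 1,2-dibromoethane | BrCCBr | starting material
4 | 1,5-dibromo-2-(2-bromoethoxy)-3-methoxybenzene | COc1cc(Br)cc(Br)c1OCCBr | intermediate
5 | 1,5-dibromo-2-(ethenyloxy)-3-methoxybenzene | COc1cc(Br)cc(Br)c1OC=C | intermediate
6 | 1,5-dibromo-2-(1,2-dibromoethoxy)-3-methoxybenzene (racemic, not isolated) | COc1cc(Br)cc(Br)c1OC(Br)CBr | intermediate
7 | 1,5-dibromo-2-{[(Z)-2-bromoethenyl]oxy}-3-methoxybenzene | COc1cc(Br)cc(Br)c1O/C=C\Br | intermediate
8 | 1,5-dibromo-2-(ethynyloxy)-3-methoxybenzene | C#COc1c(Br)cc(Br)cc1OC | intermediate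
9 | coumalic acid (2-oxo-2H-pyran-5-carboxylic acid) | O=C(O)C1=COC(=O)C=C1 | starting material
10 | 5-bromo-2H-pyran-2-one (not isolated) | O=C1C=CC(Br)=CO1 | intermediate
11 | 3,5-dibromo-2H-pyran-2-one | O=C1OC=C(Br)C=C1Br | intermediate
12 | 4,7-dibromo-5-(2,4-dibromo-6-methoxyphenoxy)-2-oxabicyclo[2.2.2]octa-5,7-dien-3-one (racemic, not isolated) | O=C1OC2C=C(Oc3c(Br)cc(Br)cc3OC)C1(Br)C=C2Br | intermediate
13 | 1,5-dibromo-2-(2,4-dibromophenoxy)-3-methoxybenzene | COc1cc(Br)cc(Br)c1Oc1ccc(Br)cc1Br | intermediate
14 | dibromo[3,5-dibromo-2-(2,4-dibromophenoxy)phenoxy]borane (not isolated) | BrB(Br)Oc1cc(Br)cc(Br)c1Oc1ccc(Br)cc1Br | intermediate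
15 | 3,5-dibromo-2-(2,4-dibromophenoxy)phenol | Oc1cc(Br)cc(Br)c1Oc1ccc(Br)cc1Br | intermediate
16 | 3,5,6-tribromo-2-(2,4-dibromophenoxy)phenol | Oc1c(Br)c(Br)cc(Br)c1Oc1ccc(Br)cc1Br | target

**Step count:** 9 steps in total; longest linear sequence 8 steps (steps 1–5, 7, 8, 9).

**Steps most likely to fail**

1. Step 7. The ynol ether may oligomerise faster than it cycloadds, or the cycloaddition may be too slow at a temperature the ynol ether tolerates. Fallback: the diaryl ether is made by metal-free O-arylation instead of ring construction. It sets out from phenol 2 and returns at 13. Phenol 2 is treated with bis(2,4-dibromophenyl)iodonium chloride F1 (prepared from 1,3-dibromobenzene and iodyl sulfate in sulfuric acid, precipitated as the chloride) and NaOH in aqueous dioxane at 80 °C. Ligand coupling at iodine(III) should give 13 directly.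

2. Step 5. The terminal ynol ether may decompose during its generation or isolation, through base-induced addition, hydration or self-condensation. Fallback: the bromoenol ether itself is used as an alkyne equivalent. It sets out from 7 (with 11) and returns at 13. Heating 7 with 11 in toluene at 100 °C should give, with the same regiochemistry, the bridged lactone 4,6,7-tribromo-5-(2,4-dibromo-6-methoxyphenoxy)-2-oxabicyclo[2.2.2]oct-7-en-3-one F2. Further heating in xylene at 140 °C with 2,6-lutidine should expel CO2 to give the cyclohexadiene 1,5-dibromo-3-methoxy-2-[(2,4,6-tribromocyclohexa-2,4-dien-1-yl)oxy]benzene F3, not isolated. F3 should aromatise to 13 by loss of HBr, bromide being a much better leaving group than the aryloxide.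

3. Step 9. Bromination may go in part to the para carbon C4, or run on to the tetrabromophenol. Fallback: a removable directing group fixes the site. It sets out from 15 and returns at 16. SNAr of 15 on 2-fluoropyridine (Cs2CO3, DMSO, 120 °C) should give 2-[3,5-dibromo-2-(2,4-dibromophenoxy)phenoxy]pyridine F4. Pyridine-directed Pd(II)-catalysed C–H bromination (Pd(OAc)2 cat., NBS, TsOH cat., EtOAc, 100 °C) can only reach C6 and should give 2-[2,3,5-tribromo-6-(2,4-dibromophenoxy)phenoxy]pyridine F5. N-Methylation with MeOTf (toluene, 100 °C) gives 1-methyl-2-[2,3,5-tribromo-6-(2,4-dibromophenoxy)phenoxy]pyridinium triflate F6, and NaOMe in MeOH at reflux should release 16.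

**Further compounds**
F1 | step 7 | bis(2,4-dibromophenyl)iodonium chloride | Brc1ccc([I+]c2ccc(Br)cc2Br)c(Br)c1.[Cl-]
F2 | step 5 | 4,6,7-tribromo-5-(2,4-dibromo-6-methoxyphenoxy)-2-oxabicyclo[2.2.2]oct-7-en-3-one (racemic) | O=C1OC2C(Br)C(Oc3c(Br)cc(Br)cc3OC)C1(Br)C=C2Br
F3 | step 5 | 1,5-dibromo-3-methoxy-2-[(2,4,6-tribromocyclohexa-2,4-dien-1-yl)oxy]benzene (racemic) | COc1cc(Br)cc(Br)c1OC1C(Br)C=C(Br)C=C1Br
F4 | step 9 | 2-[3,5-dibromo-2-(2,4-dibromophenoxy)phenoxy]pyridine | Brc1ccc(Oc2c(Br)cc(Br)cc2Oc2ccccn2)c(Br)c1
F5 | step 9 | 2-[2,3,5-tribromo-6-(2,4-dibromophenoxy)phenoxy]pyridine | Brc1ccc(Oc2c(Br)cc(Br)c(Br)c2Oc2ccccn2)c(Br)c1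
F6 | step 9 | 1-methyl-2-[2,3,5-tribromo-6-(2,4-dibromophenoxy)phenoxy]pyridinium trifluoromethanesulfonate | C[n+]1ccccc1Oc1c(Br)c(Br)cc(Br)c1Oc1ccc(Br)cc1Br.[O-]S(=O)(=O)C(F)(F)F
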